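**Strategy**

1. Hansforester I is read as the linear tetraester A–B–C–D: resorcylate ring A (4-hydroxy-2-oxopentyl chain), (R)-3-hydroxybutanoate B, resorcylate ring C (2-acyloxypropyl chain) and (R)-3-hydroxybutanoic acid D.
2. Enabling feature: both benzene rings are 2,4-dihydroxy-6-alkylbenzoates (ester carbon on ring C1, OH on C2 and C4, alkyl on C6), i.e. aldol-cyclised 3,5,7-triketo esters whose ester oxygen is the secondary carbinol oxygen of an (R)-3-hydroxybutanoate.
3. Cuts: for each ring the aryl ester C(=O)–O bond (ring A carboxyl to the B oxygen, ring C carboxyl to the D oxygen) together with the ring C1–C6 bond, leading back to two 6-(2,4-dioxoalkyl)-1,3-dioxin-4-ones; then the B–C alkyl ester and the chain C–C bonds, leading to one keto-ester dioxinone and protected 3-hydroxybutanoates.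
4. Forward order: ring C is closed first on the D alcohol from a diketo-dioxinone that already carries silylated B on its side-chain oxygen; the ring C phenols are benzylated, B is desilylated, ring A is closed last on the freed B hydroxyl, and acid unmasking plus hydrogenolysis finish.
5. Stereochemistry: all four (R) centres are the carbinol carbon of purchased methyl (R)-3-hydroxybutanoate; at these carbons only O–Si and O–acyl bonds are made or broken, so every centre is carried with retention and none is created.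

Key step: step 17

Assumption: allyl hydrogen malonate is taken as a purchasable half-ester, and polycarbonyl compounds are drawn as keto tautomers although they are largely enolised (TBSO = tert-butyldimethylsilyloxy, Bn = benzyl).

**Route**

Step 1
Reactants: 1 methyl (R)-3-hydroxybutanoate
Product: 2 methyl (R)-3-(tert-butyldimethylsilyloxy)butanoate
Conditions: TBSCl, imidazole, DMF, 0 °C to rt
Reagents that add atoms: tert-butyldimethylsilyl chloride, CC(C)(C)[Si](C)(C)Cl
Why: Imidazole-promoted silyl ether formation reacts only at the O–H bond, so the (R) carbinol centre is carried unchanged.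

Step 2
Reactants: 2 methyl (R)-3-(tert-butyldimethylsilyloxy)butanoate
Product: 3 (R)-3-(tert-butyldimethylsilyloxy)butanoic acid
Conditions: LiOH·H2O, THF/MeOH/H2O, 0 °C to rt; cold 1 M HCl to pH 3
Reagents that add atoms: lithium hydroxide, [Li+].[OH-] (supplies the carboxyl OH oxygen)
Why: Ester saponification by acyl–oxygen cleavage should be faster at room temperature than E1cB loss of the poor silyloxide leaving group, and the silyl ether survives a brief cold acidification, so the centre stays (R).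

Step 3
Reactants: 1 methyl (R)-3-hydroxybutanoate
Product: 4 benzyl (R)-3-hydroxybutanoate
Conditions: BnOH (excess), Ti(OiPr)4 (cat.), toluene, 100 °C, MeOH distilled off
Reagents that add atoms: benzyl alcohol, OCc1ccccc1
Why: Titanate-catalysed transesterification exchanges only the ester alkoxy group under neutral conditions, the excess primary alcohol outcompetes the secondary hydroxyl, and the carbinol centre is not involved.

Step 4
Reactants: 3 (R)-3-(tert-butyldimethylsilyloxy)butanoic acid, 4 benzyl (R)-3-hydroxybutanoate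
Product: 5 benzyl (R)-3-{[(R)-3-(TBSO)butanoyl]oxy}butanoate
Conditions: DCC, DMAP (cat.), CH2Cl2, 0 °C to rt
Reagents that add atoms: none
Why: Steglich esterification acylates the hydroxyl oxygen of 4 with activated 3, so neither carbinol C–O bond is broken and both centres stay (R).

Step 5
Reactants: 5 benzyl (R)-3-{[(R)-3-(TBSO)butanoyl]oxy}butanoate
Product: 6 (R)-3-{[(R)-3-(TBSO)butanoyl]oxy}butanoic acid
Conditions: H2 (1 atm), Pd/C, EtOAc, rt
Reagents that add atoms: none
Why: Hydrogenolysis of the benzylic ester C–O bond over palladium leaves the silyl ether and the internal secondary alkyl ester untouched.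

Step 6
Reactants: 7 allyl hydrogen malonate, 8 2,2,6-trimethyl-4H-1,3-dioxin-4-one
Product: 11 allyl 4-(2,2-dimethyl-4-oxo-4H-1,3-dioxin-6-yl)-3-oxobutanoate, via allyl malonyl chloride 9 (not isolated), via lithium dienolate 10 (not isolated)
Conditions: 7, (COCl)2, DMF (cat.), CH2Cl2, 0 °C to rt, concentrate; 8 (excess), LiN(SiMe3)2, THF, −78 °C, then 9, −78 °C; aq. NH4Cl
Reagents that add atoms: none
Why: Vinylogous Claisen-type C-acylation, in which the dienolate formed at the 6-methyl group attacks the acid chloride through its terminal carbon and the excess dienolate takes up the more acidic β-keto ester product.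

Step 7
Reactants: 6 (R)-3-{[(R)-3-(TBSO)butanoyl]oxy}butanoic acid, 11 allyl 4-(2,2-dimethyl-4-oxo-4H-1,3-dioxin-6-yl)-3-oxobutanoate
Product: 13 allyl (5R)-2-[2-(2,2-dimethyl-4-oxo-4H-1,3-dioxin-6-yl)acetyl]-3-oxo-5-{[(R)-3-(TBSO)butanoyl]oxy}hexanoate, via acid chloride 12 (not isolated)
Conditions: 6, 1-chloro-N,N,2-trimethylprop-1-en-1-amine, CH2Cl2, 0 °C to rt; then 11, MgCl2, pyridine, CH2Cl2, 0 °C
Reagents that add atoms: none
Why: The α-chloroenamine makes the acid chloride without releasing HCl (silyl ether safe), and magnesium-mediated soft enolisation of the β-keto ester directs C-acylation to the carbon between ketone and allyl ester, the resulting tricarbonyl anion shielding the neighbouring β-acyloxy CH2 from deprotonation.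

Step 8
Reactants: 13 allyl (5R)-2-[2-(2,2-dimethyl-4-oxo-4H-1,3-dioxin-6-yl)acetyl]-3-oxo-5-{[(R)-3-(TBSO)butanoyl]oxy}hexanoate
Product: 15 (R)-7-(2,2-dimethyl-4-oxo-4H-1,3-dioxin-6-yl)-4,6-dioxoheptan-2-yl (R)-3-(TBSO)butanoate, via keto acid 14 (not isolated)
Conditions: Pd(PPh3)4 (cat.), morpholine, CH2Cl2, 0 °C to rt
Reagents that add atoms: none
Why: Tsuji–Trost deallylation, in which zerovalent palladium ionises the allyl ester, morpholine takes up the allyl group and the freed β,β'-diketo acid loses CO2 at room temperature, while the weak amine deprotonates only the central diketone methylene and so disfavours E1cB loss of the β-acyloxy group.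

Step 9
Reactants: 15 (R)-7-(2,2-dimethyl-4-oxo-4H-1,3-dioxin-6-yl)-4,6-dioxoheptan-2-yl (R)-3-(TBSO)butanoate, 4 benzyl (R)-3-hydroxybutanoate
Product: 19 benzyl (R)-3-{[2,4-dihydroxy-6-((R)-2-{[(R)-3-(TBSO)butanoyl]oxy}propyl)benzoyl]oxy}butanoate, via acylketene 16 (not isolated), via triketo ester 17 (not isolated), via cyclic aldol 18 (not isolated)
Conditions: 4 (1.5 equiv), toluene, 110 °C; then Et3N, CH2Cl2, rt; then AcOH, rt
Reagents that add atoms: none
Why: Acylketene capture and aldol aromatisation of a diketo-dioxinone, in which retro-[4+2] loss of acetone gives the ketene, the hydroxyl of 4 adds to its ketene carbon, and amine-promoted 6-exo-trig aldol of C2 onto the C7 ketone followed by dehydration gives ring C with its hindered ester in place; no stereocentre is formed or touched and no alcohol solvent is present to exchange esters.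

Step 10
Reactants: 19 benzyl (R)-3-{[2,4-dihydroxy-6-((R)-2-{[(R)-3-(TBSO)butanoyl]oxy}propyl)benzoyl]oxy}butanoate
Product: 20 benzyl (R)-3-{[2,4-bis(benzyloxy)-6-((R)-2-{[(R)-3-(TBSO)butanoyl]oxy}propyl)benzoyl]oxy}butanoate
Conditions: BnBr, K2CO3, Bu4NI (cat.), DMF, rt
Reagents that add atoms: benzyl bromide, BrCc1ccccc1
Why: Williamson etherification, in which carbonate deprotonates only the two phenols (not the ester α-C–H, so the β-aroyloxy and β-silyloxy groups should not be eliminated) and DMF lets the hydrogen-bonded ortho phenol alkylate as well.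

Step 11
Reactants: 20 benzyl (R)-3-{[2,4-bis(benzyloxy)-6-((R)-2-{[(R)-3-(TBSO)butanoyl]oxy}propyl)benzoyl]oxy}butanoate
Product: 21 benzyl (R)-3-{[2,4-bis(benzyloxy)-6-((R)-2-{[(R)-3-hydroxybutanoyl]oxy}propyl)benzoyl]oxy}butanoate
Conditions: HF·pyridine, pyridine, THF, 0 °C to rt
Reagents that add atoms: none
Why: Fluoride-driven Si–O cleavage under buffered, weakly acidic conditions leaves the four esters and the benzyl ethers intact and does not touch the carbinol C–O bond.

Step 12
Reactants: 3 (R)-3-(tert-butyldimethylsilyloxy)butanoic acid, 7 allyl hydrogen malonate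
Product: 25 allyl (R)-5-(TBSO)-3-oxohexanoate, via imidazolide 22 (not isolated), via magnesium malonate 23 (not isolated), via acylmalonic half-ester 24 (not isolated)
Conditions: 3, CDI, THF, rt; 7, Mg(OEt)2, THF, rt, evaporate; combine in THF, rt to 40 °C; cold 0.5 M HCl work-up
Reagents that add atoms: none
Why: Masamune–Brooks β-keto ester synthesis, in which the neutral magnesium malonate chelate is C-acylated by the imidazolide and then loses CO2, with no strong base present that could eliminate the β-silyloxy group.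

Step 13
Reactants: 25 allyl (R)-5-(TBSO)-3-oxohexanoate
Product: 26 allyl 2-{2-[(R)-2-(TBSO)propyl]-1,3-dioxolan-2-yl}acetate
Conditions: TMSOCH2CH2OTMS, TMSOTf (cat.), CH2Cl2, −78 to −20 °C; pyridine quench
Reagents that add atoms: 1,2-bis(trimethylsilyloxy)ethane, C[Si](C)(C)OCCO[Si](C)(C)C
Why: Noyori ketalisation forms the dioxolane aprotically at low temperature, driven by formation of hexamethyldisiloxane, under which the secondary silyl ether and the allyl ester should persist.

Step 14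
Reactants: 26 allyl 2-{2-[(R)-2-(TBSO)propyl]-1,3-dioxolan-2-yl}acetate
Product: 27 2-{2-[(R)-2-(TBSO)propyl]-1,3-dioxolan-2-yl}acetic acid
Conditions: Pd(PPh3)4 (cat.), morpholine, THF, rt; pH 4 buffer work-up
Reagents that add atoms: none
Why: Tsuji–Trost deallylation with zerovalent palladium under neutral conditions, after which the acid cannot decarboxylate because its β-carbonyl is masked as the ketal.

Step 15
Reactants: 27 2-{2-[(R)-2-(TBSO)propyl]-1,3-dioxolan-2-yl}acetic acid, 11 allyl 4-(2,2-dimethyl-4-oxo-4H-1,3-dioxin-6-yl)-3-oxobutanoate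
Product: 29 allyl 2-[2-(2,2-dimethyl-4-oxo-4H-1,3-dioxin-6-yl)acetyl]-3-oxo-4-{2-[(R)-2-(TBSO)propyl]-1,3-dioxolan-2-yl}butanoate, via acid chloride 28 (not isolated)
Conditions: 27, 1-chloro-N,N,2-trimethylprop-1-en-1-amine, CH2Cl2, 0 °C; then 11, MgCl2, pyridine, CH2Cl2, 0 °C
Reagents that add atoms: none
Why: HCl-free acid chloride formation keeps the ketal and silyl ether intact, and magnesium-mediated soft enolisation of the β-keto ester gives C-acylation between ketone and allyl ester as in step 7.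

Step 16
Reactants: 29 allyl 2-[2-(2,2-dimethyl-4-oxo-4H-1,3-dioxin-6-yl)acetyl]-3-oxo-4-{2-[(R)-2-(TBSO)propyl]-1,3-dioxolan-2-yl}butanoate
Product: 31 6-(5-{2-[(R)-2-(TBSO)propyl]-1,3-dioxolan-2-yl}-2,4-dioxopentyl)-2,2-dimethyl-4H-1,3-dioxin-4-one, via keto acid 30 (not isolated)
Conditions: Pd(PPh3)4 (cat.), morpholine, CH2Cl2, 0 °C to rt
Reagents that add atoms: none
Why: Tsuji–Trost deallylation followed by spontaneous decarboxylation of the β,β'-diketo acid, as in step 8, under conditions to which the dioxolane and silyl ether are inert.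

Step 17
Reactants: 31 6-(5-{2-[(R)-2-(TBSO)propyl]-1,3-dioxolan-2-yl}-2,4-dioxopentyl)-2,2-dimethyl-4H-1,3-dioxin-4-one, 21 benzyl (R)-3-{[2,4-bis(benzyloxy)-6-((R)-2-{[(R)-3-hydroxybutanoyl]oxy}propyl)benzoyl]oxy}butanoate
Product: 35 benzyl (R)-3-{[2,4-bis(benzyloxy)-6-((R)-2-{[(R)-3-{[2,4-dihydroxy-6-({2-[(R)-2-(TBSO)propyl]-1,3-dioxolan-2-yl}methyl)benzoyl]oxy}butanoyl]oxy}propyl)benzoyl]oxy}butanoate, via acylketene 32 (not isolated), via triketo ester 33 (not isolated), via cyclic aldol 34 (not isolated)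
Conditions: 31 (1.3 equiv), 21, toluene, 110 °C; then Et3N, CH2Cl2, rt; then AcOH, rt
Reagents that add atoms: none
Why: Heating 31 triggers a retro-[4+2] that expels acetone and gives acylketene 32, whose ketene carbon is attacked by the only free hydroxyl of 21 (the B carbinol oxygen), forming the aryl-ester C(=O)–O bond as triketo ester 33. Triethylamine then enolises the C2 methylene between the ester and the C3 ketone, which adds to the C7 ketone in a 6-exo-trig aldol closure (6-enolexo-exo-trig), and acid-assisted loss of water from aldol 34 with enolisation of the C3 and C5 ketones gives benzene ring A. The closest known reaction type is the thermolysis of 6-(2,4-dioxoalkyl)-1,3-dioxin-4-ones with alcohols followed by aldol aromatisation to 6-alkyl-2,4-dihydroxybenzoates, applied here to a more functionalised pair of partners. No stereocentre is formed in the product (the two sp3 ring carbons of 34 are lost on aromatisation), and the four existing (R) centres are spectators because acylation occurs on oxygen with retention. Chemoselectivity rests on 21 having a single hydroxyl (ring C phenols benzylated) and on neutral capture; regioselectivity rests on the dioxolane, which removes the fourth ketone so that only the C2-to-C7 closure is available and the C4-to-C9 alternative does not exist; the weak amine and the absence of alcohol solvent protect the ester bonds.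

Step 18
Reactants: 35 (protected tetraester from step 17)
Product: 36 benzyl (R)-3-{[2,4-bis(benzyloxy)-6-((R)-2-{[(R)-3-{[2,4-dihydroxy-6-((R)-4-hydroxy-2-oxopentyl)benzoyl]oxy}butanoyl]oxy}propyl)benzoyl]oxy}butanoate
Conditions: 1 M aq. HCl/THF (1:3), 0 °C to rt, short contact; pH 7 buffer quench
Reagents that add atoms: water, O (supplies the ketone oxygen)
Why: Acid-catalysed ketal hydrolysis and acidolysis of the secondary silyl ether proceed in dilute acid at room temperature, where the hindered aryl esters, the alkyl esters and the benzyl ethers are stable, and the short contact time is meant to forestall closure of the unmasked benzylic ketone onto the ortho ester.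

Step 19
Reactants: 36 (tribenzyl-protected hydroxy ketone from step 18)
Product: 37 Hansforester I
Conditions: H2 (1 atm), Pd/C, EtOAc, rt
Reagents that add atoms: none
Why: Hydrogenolysis cleaves the two aryl benzyl ethers and the benzyl ester, while the aliphatic ketone, the aryl esters and the homobenzylic (not benzylic) ester C–O bond are not reduced under these neutral conditions, so all four (R) centres reach the target unchanged.

**Compound list**

1 | methyl (R)-3-hydroxybutanoate | C[C@@H](O)CC(=O)OC | starting material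
2 | methyl (R)-3-(tert-butyldimethylsilyloxy)butanoate | C[C@@H](O[Si](C)(C)C(C)(C)C)CC(=O)OC | intermediate
3 | (R)-3-(tert-butyldimethylsilyloxy)butanoic acid | C[C@@H](O[Si](C)(C)C(C)(C)C)CC(=O)O | intermediate
4 | benzyl (R)-3-hydroxybutanoate | C[C@@H](O)CC(=O)OCc1ccccc1 | intermediate
5 | benzyl (R)-3-{[(R)-3-(TBSO)butanoyl]oxy}butanoate | C[C@@H](O[Si](C)(C)C(C)(C)C)CC(=O)O[C@H](C)CC(=O)OCc1ccccc1 | intermediate
6 | (R)-3-{[(R)-3-(TBSO)butanoyl]oxy}butanoic acid | C[C@@H](O[Si](C)(C)C(C)(C)C)CC(=O)O[C@H](C)CC(=O)O | intermediate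
7 | allyl hydrogen malonate | C=CCOC(=O)CC(=O)O | starting material
8 | 2,2,6-trimethyl-4H-1,3-dioxin-4-one | CC1=CC(=O)OC(C)(C)O1 | starting material
9 | allyl 3-chloro-3-oxopropanoate (allyl malonyl chloride) | C=CCOC(=O)CC(=O)Cl | intermediate (not isolated)
10 | lithium 2,2-dimethyl-6-methylidene-6H-1,3-dioxin-4-olate (dienolate of 8) | [Li+].C=C1C=C([O-])OC(C)(C)O1 | intermediate (not isolated)
11 | allyl 4-(2,2-dimethyl-4-oxo-4H-1,3-dioxin-6-yl)-3-oxobutanoate | C=CCOC(=O)CC(=O)CC1=CC(=O)OC(C)(C)O1 | intermediate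
12 | (R)-3-{[(R)-3-(TBSO)butanoyl]oxy}butanoyl chloride | C[C@@H](O[Si](C)(C)C(C)(C)C)CC(=O)O[C@H](C)CC(=O)Cl | intermediate (not isolated)
13 | allyl (5R)-2-[2-(2,2-dimethyl-4-oxo-4H-1,3-dioxin-6-yl)acetyl]-3-oxo-5-{[(R)-3-(TBSO)butanoyl]oxy}hexanoate (C2 undefined, enolised) | C=CCOC(=O)C(C(=O)CC1=CC(=O)OC(C)(C)O1)C(=O)C[C@@H](C)OC(=O)C[C@@H](C)O[Si](C)(C)C(C)(C)C | intermediate
14 | (5R)-2-[2-(2,2-dimethyl-4-oxo-4H-1,3-dioxin-6-yl)acetyl]-3-oxo-5-{[(R)-3-(TBSO)butanoyl]oxy}hexanoic acid | OC(=O)C(C(=O)CC1=CC(=O)OC(C)(C)O1)C(=O)C[C@@H](C)OC(=O)C[C@@H](C)O[Si](C)(C)C(C)(C)C | intermediate (not isolated)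
15 | (R)-7-(2,2-dimethyl-4-oxo-4H-1,3-dioxin-6-yl)-4,6-dioxoheptan-2-yl (R)-3-(TBSO)butanoate | CC1(C)OC(CC(=O)CC(=O)C[C@@H](C)OC(=O)C[C@@H](C)O[Si](C)(C)C(C)(C)C)=CC(=O)O1 | intermediate
16 | (R)-4,6,8,10-tetraoxodec-9-en-2-yl (R)-3-(TBSO)butanoate (acylketene, C10 is the ketene carbon) | O=C=CC(=O)CC(=O)CC(=O)C[C@@H](C)OC(=O)C[C@@H](C)O[Si](C)(C)C(C)(C)C | intermediate (not isolated)
17 | benzyl (R)-3-{[(R)-9-{[(R)-3-(TBSO)butanoyl]oxy}-3,5,7-trioxodecanoyl]oxy}butanoate | C[C@@H](O[Si](C)(C)C(C)(C)C)CC(=O)O[C@H](C)CC(=O)CC(=O)CC(=O)CC(=O)O[C@H](C)CC(=O)OCc1ccccc1 | intermediate (not isolated)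
18 | benzyl (R)-3-{[2-hydroxy-4,6-dioxo-2-((R)-2-{[(R)-3-(TBSO)butanoyl]oxy}propyl)cyclohexane-1-carbonyl]oxy}butanoate (two transient ring centres undefined) | C[C@@H](O[Si](C)(C)C(C)(C)C)CC(=O)O[C@H](C)CC1(O)CC(=O)CC(=O)C1C(=O)O[C@H](C)CC(=O)OCc1ccccc1 | intermediate (not isolated)
19 | benzyl (R)-3-{[2,4-dihydroxy-6-((R)-2-{[(R)-3-(TBSO)butanoyl]oxy}propyl)benzoyl]oxy}butanoate | C[C@H](Cc1cc(O)cc(O)c1C(=O)O[C@H](C)CC(=O)OCc1ccccc1)OC(=O)C[C@@H](C)O[Si](C)(C)C(C)(C)C | intermediate
20 | benzyl (R)-3-{[2,4-bis(benzyloxy)-6-((R)-2-{[(R)-3-(TBSO)butanoyl]oxy}propyl)benzoyl]oxy}butanoate | C[C@H](Cc1cc(OCc2ccccc2)cc(OCc2ccccc2)c1C(=O)O[C@H](C)CC(=O)OCc1ccccc1)OC(=O)C[C@@H](C)O[Si](C)(C)C(C)(C)C | intermediate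
21 | benzyl (R)-3-{[2,4-bis(benzyloxy)-6-((R)-2-{[(R)-3-hydroxybutanoyl]oxy}propyl)benzoyl]oxy}butanoate | C[C@H](Cc1cc(OCc2ccccc2)cc(OCc2ccccc2)c1C(=O)O[C@H](C)CC(=O)OCc1ccccc1)OC(=O)C[C@@H](C)O | intermediate
22 | (R)-3-(TBSO)-1-(1H-imidazol-1-yl)butan-1-one | C[C@@H](O[Si](C)(C)C(C)(C)C)CC(=O)n1ccnc1 | intermediate (not isolated)
23 | magnesium bis(allyl malonate), Mg(O2CCH2CO2CH2CH=CH2)2 | [Mg+2].C=CCOC(=O)CC(=O)[O-].C=CCOC(=O)CC(=O)[O-] | intermediate (not isolated)
24 | (5R)-2-[(allyloxy)carbonyl]-5-(TBSO)-3-oxohexanoic acid (C2 undefined) | C[C@@H](O[Si](C)(C)C(C)(C)C)CC(=O)C(C(=O)O)C(=O)OCC=C | intermediate (not isolated)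
25 | allyl (R)-5-(TBSO)-3-oxohexanoate | C[C@@H](O[Si](C)(C)C(C)(C)C)CC(=O)CC(=O)OCC=C | intermediate
26 | allyl 2-{2-[(R)-2-(TBSO)propyl]-1,3-dioxolan-2-yl}acetate | C[C@@H](O[Si](C)(C)C(C)(C)C)CC1(CC(=O)OCC=C)OCCO1 | intermediate
27 | 2-{2-[(R)-2-(TBSO)propyl]-1,3-dioxolan-2-yl}acetic acid | C[C@@H](O[Si](C)(C)C(C)(C)C)CC1(CC(=O)O)OCCO1 | intermediate
28 | 2-{2-[(R)-2-(TBSO)propyl]-1,3-dioxolan-2-yl}acetyl chloride | C[C@@H](O[Si](C)(C)C(C)(C)C)CC1(CC(=O)Cl)OCCO1 | intermediate (not isolated)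
29 | allyl 2-[2-(2,2-dimethyl-4-oxo-4H-1,3-dioxin-6-yl)acetyl]-3-oxo-4-{2-[(R)-2-(TBSO)propyl]-1,3-dioxolan-2-yl}butanoate (C2 undefined, enolised) | C=CCOC(=O)C(C(=O)CC1=CC(=O)OC(C)(C)O1)C(=O)CC2(C[C@@H](C)O[Si](C)(C)C(C)(C)C)OCCO2 | intermediate
30 | 2-[2-(2,2-dimethyl-4-oxo-4H-1,3-dioxin-6-yl)acetyl]-3-oxo-4-{2-[(R)-2-(TBSO)propyl]-1,3-dioxolan-2-yl}butanoic acid | OC(=O)C(C(=O)CC1=CC(=O)OC(C)(C)O1)C(=O)CC2(C[C@@H](C)O[Si](C)(C)C(C)(C)C)OCCO2 | intermediate (not isolated)
31 | 6-(5-{2-[(R)-2-(TBSO)propyl]-1,3-dioxolan-2-yl}-2,4-dioxopentyl)-2,2-dimethyl-4H-1,3-dioxin-4-one | CC1(C)OC(CC(=O)CC(=O)CC2(C[C@@H](C)O[Si](C)(C)C(C)(C)C)OCCO2)=CC(=O)O1 | intermediate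
32 | 8-{2-[(R)-2-(TBSO)propyl]-1,3-dioxolan-2-yl}oct-1-ene-1,3,5,7-tetraone (acylketene) | O=C=CC(=O)CC(=O)CC(=O)CC1(C[C@@H](C)O[Si](C)(C)C(C)(C)C)OCCO1 | intermediate (not isolated)
33 | 3,5,7-trioxo-8-{2-[(R)-2-(TBSO)propyl]-1,3-dioxolan-2-yl}octanoate ester of 21 at the B hydroxyl | C[C@H](Cc1cc(OCc2ccccc2)cc(OCc2ccccc2)c1C(=O)O[C@H](C)CC(=O)OCc1ccccc1)OC(=O)C[C@@H](C)OC(=O)CC(=O)CC(=O)CC(=O)CC1(C[C@@H](C)O[Si](C)(C)C(C)(C)C)OCCO1 | intermediate (not isolated)
34 | 2-hydroxy-4,6-dioxo-2-({2-[(R)-2-(TBSO)propyl]-1,3-dioxolan-2-yl}methyl)cyclohexane-1-carboxylate ester of 21 at the B hydroxyl (two transient ring centres undefined) | C[C@H](Cc1cc(OCc2ccccc2)cc(OCc2ccccc2)c1C(=O)O[C@H](C)CC(=O)OCc1ccccc1)OC(=O)C[C@@H](C)OC(=O)C1C(=O)CC(=O)CC1(O)CC2(C[C@@H](C)O[Si](C)(C)C(C)(C)C)OCCO2 | intermediate (not isolated)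
35 | benzyl (R)-3-{[2,4-bis(benzyloxy)-6-((R)-2-{[(R)-3-{[2,4-dihydroxy-6-({2-[(R)-2-(TBSO)propyl]-1,3-dioxolan-2-yl}methyl)benzoyl]oxy}butanoyl]oxy}propyl)benzoyl]oxy}butanoate | C[C@H](Cc1cc(OCc2ccccc2)cc(OCc2ccccc2)c1C(=O)O[C@H](C)CC(=O)OCc1ccccc1)OC(=O)C[C@@H](C)OC(=O)c1c(O)cc(O)cc1CC2(C[C@@H](C)O[Si](C)(C)C(C)(C)C)OCCO2 | intermediate
36 | benzyl (R)-3-{[2,4-bis(benzyloxy)-6-((R)-2-{[(R)-3-{[2,4-dihydroxy-6-((R)-4-hydroxy-2-oxopentyl)benzoyl]oxy}butanoyl]oxy}propyl)benzoyl]oxy}butanoate | C[C@H](Cc1cc(OCc2ccccc2)cc(OCc2ccccc2)c1C(=O)O[C@H](C)CC(=O)OCc1ccccc1)OC(=O)C[C@@H](C)OC(=O)c1c(O)cc(O)cc1CC(=O)C[C@@H](C)O | intermediate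
37 | Hansforester I, (R)-3-{[2,4-dihydroxy-6-((R)-2-{[(R)-3-{[2,4-dihydroxy-6-((R)-4-hydroxy-2-oxopentyl)benzoyl]oxy}butanoyl]oxy}propyl)benzoyl]oxy}butanoic acid | C[C@H](Cc1cc(O)cc(O)c1C(=O)O[C@H](C)CC(=O)O)OC(=O)C[C@@H](C)OC(=O)c1c(O)cc(O)cc1CC(=O)C[C@@H](C)O | target

**Totals**

Total step count: 19 steps, each telescoped operation counted once.
Longest linear sequence: 12 steps from 1 (steps 1, 2, 4, 5, 7, 8, 9, 10, 11, 17, 18, 19); the ring A branch (steps 1, 2, 12 to 19) is 10 steps.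

**Steps most likely to fail**

Step 9. Under the amine base the C7 ketone of the open-chain triketo ester can enolise toward C8 and expel the C9 carboxylate (E1cB loss of the B unit), in competition with the aldol closure. The same β-acyloxy ketone liability is present during steps 7 and 8. The fallback sets out from 3 and 11 and returns to the route at 20. It carries the side-chain oxygen as a silyl ether, a far poorer leaving group, and attaches B only after ring C exists. Acid 3 is converted with 1-chloro-N,N,2-trimethylprop-1-en-1-amine into (R)-3-(TBSO)butanoyl chloride F1, which C-acylates 11 (MgCl2, pyridine) to the silyloxy diketo ester F2. Pd(PPh3)4 and morpholine then give, through the keto acid F3, the silyloxy diketo-dioxinone F4. Heating F4 with 4 in toluene, then Et3N and AcOH, should lead through the acylketene F5, the triketo ester F6 and the cyclic aldol F7 to the silyl-protected ring C resorcylate F8. Benzylation (BnBr, K2CO3, DMF) gives the dibenzyl ether F9, and HF·pyridine frees the side-chain alcohol F10. F10 is acylated at once with F1 and pyridine at low temperature, before the hydroxyl can lactonise onto the neighbouring aryl ester, to give 20.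

Step 18. The aqueous acid needed to open the dioxolane also promotes enolisation of the unmasked benzylic ketone toward ring A, so closure onto the ortho ester with expulsion of the B–C–D alcohol (isocoumarin formation) or dehydration of the β-hydroxy ketone can compete with clean unmasking. The fallback sets out from 35 and returns at 36. It gives up the single hydrolytic operation for two orthogonal, non-hydrolytic unmaskings. HF·pyridine in THF/pyridine first cleaves only the silyl ether to give the hydroxy ketal F11. The ketal is then transferred to the solvent by exchange in dry acetone with a catalytic amount of pyridinium p-toluenesulfonate at rt to 40 °C, which should give 36 without exposure to aqueous mineral acid.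

Step 17. Bimolecular capture of the acylketene by the hindered secondary hydroxyl of the advanced alcohol at near-equimolar stoichiometry may lose out to ketene dimerisation. At the base stage an enol oxygen of the triketo ester may also lactonise onto the new ester (pyrone formation) and expel the alcohol again. The fallback sets out from 31 and returns at 35. It forms ring A before the ester bond. Treating 31 with Et3N in CH2Cl2 and then AcOH, with no external alcohol and no heating, should give by intramolecular aldol condensation of dioxinone C5 onto the distal ketone the isopropylidene-protected resorcylate 7-hydroxy-2,2-dimethyl-5-({2-[(R)-2-(TBSO)propyl]-1,3-dioxolan-2-yl}methyl)-4H-1,3-benzodioxin-4-one F12. Irradiation of F12 at about 300 nm in CH2Cl2 with 21 at rt expels acetone and generates the ortho-quinone ketene F13. This is captured by the B hydroxyl of 21 under neutral conditions (photochemical salicylate transfer from a benzodioxinone) and gives 35 directly, with both ring A phenols free.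

**Further compounds**

F1 | step 9 | (R)-3-(TBSO)butanoyl chloride | C[C@@H](O[Si](C)(C)C(C)(C)C)CC(=O)Cl
F2 | step 9 | allyl (5R)-5-(TBSO)-2-[2-(2,2-dimethyl-4-oxo-4H-1,3-dioxin-6-yl)acetyl]-3-oxohexanoate | C=CCOC(=O)C(C(=O)CC1=CC(=O)OC(C)(C)O1)C(=O)C[C@@H](C)O[Si](C)(C)C(C)(C)C
F3 | step 9 | (5R)-5-(TBSO)-2-[2-(2,2-dimethyl-4-oxo-4H-1,3-dioxin-6-yl)acetyl]-3-oxohexanoic acid | OC(=O)C(C(=O)CC1=CC(=O)OC(C)(C)O1)C(=O)C[C@@H](C)O[Si](C)(C)C(C)(C)C
F4 | step 9 | 6-[(6R)-6-(TBSO)-2,4-dioxoheptyl]-2,2-dimethyl-4H-1,3-dioxin-4-one | CC1(C)OC(CC(=O)CC(=O)C[C@@H](C)O[Si](C)(C)C(C)(C)C)=CC(=O)O1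
F5 | step 9 | (R)-9-(TBSO)dec-1-ene-1,3,5,7-tetraone (acylketene) | O=C=CC(=O)CC(=O)CC(=O)C[C@@H](C)O[Si](C)(C)C(C)(C)C
F6 | step 9 | benzyl (R)-3-{[(R)-9-(TBSO)-3,5,7-trioxodecanoyl]oxy}butanoate | C[C@@H](O[Si](C)(C)C(C)(C)C)CC(=O)CC(=O)CC(=O)CC(=O)O[C@H](C)CC(=O)OCc1ccccc1
F7 | step 9 | benzyl (R)-3-{[2-hydroxy-4,6-dioxo-2-((R)-2-(TBSO)propyl)cyclohexane-1-carbonyl]oxy}butanoate | C[C@@H](O[Si](C)(C)C(C)(C)C)CC1(O)CC(=O)CC(=O)C1C(=O)O[C@H](C)CC(=O)OCc1ccccc1
F8 | step 9 | benzyl (R)-3-{[2,4-dihydroxy-6-((R)-2-(TBSO)propyl)benzoyl]oxy}butanoate | C[C@H](Cc1cc(O)cc(O)c1C(=O)O[C@H](C)CC(=O)OCc1ccccc1)O[Si](C)(C)C(C)(C)C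
F9 | step 9 | benzyl (R)-3-{[2,4-bis(benzyloxy)-6-((R)-2-(TBSO)propyl)benzoyl]oxy}butanoate | C[C@H](Cc1cc(OCc2ccccc2)cc(OCc2ccccc2)c1C(=O)O[C@H](C)CC(=O)OCc1ccccc1)O[Si](C)(C)C(C)(C)C
F10 | step 9 | benzyl (R)-3-{[2,4-bis(benzyloxy)-6-((R)-2-hydroxypropyl)benzoyl]oxy}butanoate | C[C@H](Cc1cc(OCc2ccccc2)cc(OCc2ccccc2)c1C(=O)O[C@H](C)CC(=O)OCc1ccccc1)O
F11 | step 18 | benzyl (R)-3-{[2,4-bis(benzyloxy)-6-((R)-2-{[(R)-3-{[2,4-dihydroxy-6-({2-[(R)-2-hydroxypropyl]-1,3-dioxolan-2-yl}methyl)benzoyl]oxy}butanoyl]oxy}propyl)benzoyl]oxy}butanoate | C[C@H](Cc1cc(OCc2ccccc2)cc(OCc2ccccc2)c1C(=O)O[C@H](C)CC(=O)OCc1ccccc1)OC(=O)C[C@@H](C)OC(=O)c1c(O)cc(O)cc1CC2(C[C@@H](C)O)OCCO2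
F12 | step 17 | 7-hydroxy-2,2-dimethyl-5-({2-[(R)-2-(TBSO)propyl]-1,3-dioxolan-2-yl}methyl)-4H-1,3-benzodioxin-4-one | CC1(C)OC(=O)c2c(CC3(C[C@@H](C)O[Si](C)(C)C(C)(C)C)OCCO3)cc(O)cc2O1
F13 | step 17 | 3-hydroxy-6-(oxomethylidene)-5-({2-[(R)-2-(TBSO)propyl]-1,3-dioxolan-2-yl}methyl)cyclohexa-2,4-dien-1-one (ortho-quinone ketene) | O=C=C1C(=O)C=C(O)C=C1CC2(C[C@@H](C)O[Si](C)(C)C(C)(C)C)OCCO2
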